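The route reads the chain C5–C4–C3–C9 of the oxolane (O1, C2 bearing the catechol, C3 bearing C9, C4 bearing carbinol C7, C5) as a butenolide: C5 the carbonyl, C9 a menthyl acetal carbon. In one flask a lithiated 2-aryl-1,3-dithiane (C2 acyl anion) adds to C3. The enolate, moved to zinc, then takes O-benzylvanillin at C4. This forges C2–C3 and C4–C7 and sets C3, C4 and C7; no ring closes. The feature exploited: groups trans on this lactone become cis on the oxolane, because the final ring runs through O1 and C2 instead of C9. Precursors: the (5R)-menthyloxybutenolide, the dithiane and the aldehyde.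

Key step: step 4

Remark: the locants O1, C2–C5, C7 and C9 of the target are kept for every intermediate, and the CIP letters refer to these locants (they change with the substituents although no centre is inverted); ArG = 4-benzyloxy-3-methoxyphenyl, ArC = 3,4-bis(benzyloxy)phenyl, Men = l-menthyl, TBS = tert-butyldimethylsilyl.

Step 1
Reactants: 1 furfural
Product: 3 5-hydroxyfuran-2(5H)-one (racemic hemiacetal), via furfural endoperoxide 2 (not isolated)
Conditions: O2, visible light, rose bengal (C20H2Cl4I4Na2O5, cat), MeOH, 0–20 °C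
Reagents that add atoms: oxygen, O=O
Why: Dye-sensitised photooxygenation, in which singlet oxygen adds [4+2] across the furan to give 2 and methanol strips the formyl group as its formate ester; the hemiacetal carbon (future C9) forms racemic and is fixed in step 2.

Step 2
Reactants: 3 5-hydroxyfuran-2(5H)-one; 4 l-menthol
Product: 5 (5R)-5-(l-menthyloxy)furan-2(5H)-one
Conditions: (1S)-camphor-10-sulfonic acid (cat), toluene, reflux, Dean–Stark; crystallisation from petroleum ether, −20 °C; mother liquor re-equilibrated with the acid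
Reagents that add atoms: none
Why: Acid-catalysed acetalisation of the pseudo-acid hydroxyl gives both C9 epimers, which interconvert through the ring oxocarbenium ion, and the less soluble (5R) epimer should be drawn out by crystallisation, so C9 is set by the menthyl group through crystallisation-driven epimer enrichment.

Step 3
Reactants: 6 3,4-bis(benzyloxy)benzaldehyde
Product: 7 2-[3,4-bis(benzyloxy)phenyl]-1,3-dithiane
Conditions: HS(CH2)3SH, BF3·OEt2 (cat), CH2Cl2, 0 °C to rt
Reagents that add atoms: propane-1,3-dithiol, SCCCS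
Why: Lewis-acid-catalysed dithioacetalisation of an aromatic aldehyde, to which aryl benzyl ethers are inert at this temperature; no stereocentre is formed.

Step 4
Reactants: 7 2-[3,4-bis(benzyloxy)phenyl]-1,3-dithiane; 5 (5R)-5-(l-menthyloxy)furan-2(5H)-one; 8 4-benzyloxy-3-methoxybenzaldehyde
Product: 12 all-trans Michael–aldol adduct (3R,4S,7R,9R), via 2-lithiodithiane 9 (not isolated), via lithium enolate 10 (not isolated), via chlorozinc enolate 11 (not isolated)
Conditions: 7, n-BuLi, THF, −78 to −30 °C; 5, −78 °C; ZnCl2 (THF), −78 °C; 8, −78 to −50 °C; aq NH4Cl, −50 °C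
Reagents that add atoms: none
Why: n-BuLi deprotonates 7 to the sulfur-stabilised benzylic carbanion 9, which adds in the 1,4 sense to butenolide 5 at C3 to give the ring-locked enolate 10; after lithium–zinc exchange (11) this adds to aldehyde 8 at C4 through a closed six-membered chair (Zimmerman–Traxler type), and cold NH4Cl releases 12. The closest known reaction type is the tandem conjugate addition–aldol trapping of lithiated aryl dithioacetals on 5-alkoxybutenolides. No ring is closed, so no mode of closure applies; the lactone ring is only a rigid template. C3 is controlled by the C9 menthyloxy group, which blocks its own face so that 9 enters anti to it; C4 is controlled by the bulky new dithianyl group on C3, which sends the aldehyde to the opposite face; C7 is controlled by the enolate geometry, because the ring holds the metal-bearing oxygen trans to C3 (E enolate) and the chair with ArG equatorial then leads to the anti aldol, which is 7R in this series. The step needs 1,4 over 1,2 addition (secured by the soft, delocalised 2-aryl dithiane anion and the open β-carbon), two face selectivities (secured by C9 and then by C3) and anti over syn at C7 (secured only by the ring-fixed enolate geometry). Since the last is the weakest, zinc replaces lithium: it binds both oxygens more tightly, which tightens the chair, and if the addition turns reversible the chelate with both substituents equatorial is again the anti one.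

Step 5
Reactants: 12 all-trans Michael–aldol adduct
Product: 13 C7 TBS ether of the adduct (3R,4S,7R,9R)
Conditions: TBSOTf, 2,6-lutidine, CH2Cl2, −40 to 0 °C
Reagents that add atoms: tert-butyldimethylsilyl triflate (TBSOTf), CC(C)(C)[Si](C)(C)OS(=O)(=O)C(F)(F)F
Why: Standard O-silylation with a silyl triflate and a hindered pyridine base caps the congested benzylic carbinol at low temperature without forming an alkoxide, so retro-aldol cleavage is avoided and acetal, lactone and dithiane stay untouched.

Step 6
Reactants: 13 C7 TBS ether of the adduct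
Product: 14 C2 aryl ketone (3R,4S,7R,9R)
Conditions: MeI, CaCO3, MeCN/H2O (9:1), 40 °C
Reagents that add atoms: water, O
Why: Alkylative dithiane hydrolysis, in which S-methylation makes sulfur a leaving group and water captures the aryl-stabilised thionium ion, while the CaCO3 buffer keeps the medium near neutral so that the silyl ether, the acylal and the already all-trans C3 centre are preserved.

Step 7
Reactants: 14 C2 aryl ketone
Product: 15 (2S)-carbinol (2S,3S,4S,7R,9R)
Conditions: 2-methyl-CBS-oxazaborolidine [1-methyl-3,3-diphenyltetrahydro-1H,3H-pyrrolo[1,2-c][1,3,2]oxazaborole, C18H20BNO] (0.3 equiv, the enantiomer that delivers 2S), BH3·SMe2, THF, −20 °C; MeOH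
Reagents that add atoms: none
Why: Corey–Bakshi–Shibata reduction, in which the ketone binds the ring boron with the flat conjugated ArC ring as the large group and the nitrogen-bound borane passes hydride to the Re face of C2 through a six-membered transition state, so the catalyst of the appropriate handedness should give the (S)-benzylic carbinol while lactone, acetal, silyl and benzyl ethers are inert to borane at this temperature.

Step 8
Reactants: 15 (2S)-carbinol
Product: 17 C9 hydroxymethyl lactone O1–C2–C3–C4–C5(=O) (2S,3R,4S,7R), via C9 aldehyde lactone 16 (not isolated)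
Conditions: LiAlH(Ot-Bu)3 (2.5 equiv), then LiN(SiMe3)2 (1.05 equiv), THF, −78 to −10 °C; aq KNaC4H4O6, 0 °C
Reagents that add atoms: none
Why: The lithium alkoxide of 15 attacks the activated acylal carbonyl C5 (alkoxide-induced translactonisation, an intramolecular transesterification), the expelled C9 hemiacetal oxide sheds menthoxide to give aldehyde 16, and the hindered aluminium hydride already present, which reduces aldehydes but not γ-lactones at this temperature, takes 16 to the primary alcohol before C3 can epimerise or the C2 acyloxy group can β-eliminate; no stereocentre is made or broken.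

Step 9
Reactants: 17 C9 hydroxymethyl lactone
Product: 18 C7,C9 bis-TBS lactone (2S,3R,4S,7R)
Conditions: TBSCl, imidazole, DMF, 0 °C to rt
Reagents that add atoms: tert-butyldimethylsilyl chloride (TBSCl), CC(C)(C)[Si](C)(C)Cl
Why: Imidazole-promoted silylation of a primary alcohol, carried out at once because it also blocks acyl migration back from O1 to O9 and keeps C9 distinct from C5 in the next step.

Step 10
Reactants: 18 C7,C9 bis-TBS lactone
Product: 19 C2,C5 diol (2S,3R,4R,7R)
Conditions: LiAlH4, THF, −10 to 0 °C; Na2SO4·10H2O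
Reagents that add atoms: none
Why: Hydride reduction of a γ-lactone to the 1,4-diol, to which silyl and benzyl ethers are inert, and the cold aluminium alkoxides should be too weakly basic to pass the C7 silyl group to O5.

Step 11
Reactants: 19 C2,C5 diol
Product: 21 protected oxolane (2S,3R,4R,7R), via C5 tosylate 20 (not isolated)
Conditions: TsCl, Et3N, 4-(dimethylamino)pyridine (cat), CH2Cl2, 0 to 40 °C
Reagents that add atoms: none
Why: Selective sulfonylation of the primary C5 hydroxyl over the hindered secondary benzylic C2 hydroxyl, followed by 5-exo-tet Williamson-type displacement by the C2 oxygen, closes the oxolane with retention at C2 because the C2–O bond is never broken, which gives the 2,3-trans-3,4-cis ring.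

Step 12
Reactants: 21 protected oxolane
Product: 22 tri-O-benzyl derivative of the target (2S,3R,4R,7R)
Conditions: Bu4NF, THF, 0 °C to rt
Reagents that add atoms: none
Why: Fluoride-driven cleavage of both silyl ethers under non-acidic conditions, done while the phenols are still benzylated so that no quinone methide can form at C7 or C2.

Step 13
Reactants: 22 tri-O-benzyl derivative of the target
Product: 23 target (2S,3R,4R,7R)
Conditions: H2 (1 atm), 10% Pd on carbon, EtOAc/EtOH, rt, stopped after uptake of 3 equiv
Reagents that add atoms: none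
Why: Heterogeneous hydrogenolysis of the three aryl benzyl ethers, which in a neutral solvent are cleaved far faster than the secondary benzylic C7–OH and C2–O1 bonds, and only filtration and evaporation are needed for the acid- and air-sensitive catechol.

Compound list
1 | furfural (furan-2-carbaldehyde) | O=Cc1ccco1 | starting material
2 | furfural endoperoxide, 2,3,7-trioxabicyclo[2.2.1]hept-5-ene-1-carbaldehyde (racemic, not isolated) | O=CC12OOC(C=C1)O2 | intermediate
3 | 5-hydroxyfuran-2(5H)-one (racemic hemiacetal) | O=C1C=CC(O)O1 | intermediate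
4 | l-menthol, (1R,2S,5R)-2-isopropyl-5-methylcyclohexan-1-ol | C[C@@H]1CC[C@H]([C@@H](C1)O)C(C)C | starting material
5 | (5R)-5-(l-menthyloxy)furan-2(5H)-one (carbonyl = C5, acetal carbon = C9, 9R) | O=C1C=C[C@H](O[C@@H]2C[C@H](C)CC[C@H]2C(C)C)O1 | intermediate
6 | 3,4-bis(benzyloxy)benzaldehyde | O=Cc1ccc(OCc2ccccc2)c(OCc2ccccc2)c1 | starting material
7 | 2-[3,4-bis(benzyloxy)phenyl]-1,3-dithiane | C1CSC(SC1)c1ccc(OCc2ccccc2)c(OCc2ccccc2)c1 | intermediate
8 | 4-benzyloxy-3-methoxybenzaldehyde (O-benzylvanillin) | COc1cc(C=O)ccc1OCc1ccccc1 | starting material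
9 | 2-lithio-2-[3,4-bis(benzyloxy)phenyl]-1,3-dithiane (not isolated) | [Li]C1(SCCCS1)c1ccc(OCc2ccccc2)c(OCc2ccccc2)c1 | intermediate
10 | lithium enolate (3R,9R) of the Michael adduct: C5(OLi)=C4, 2-ArC-dithian-2-yl on C3 trans to OMen on C9 (not isolated) | [Li]OC1=C[C@@H](C2(SCCCS2)c2ccc(OCc3ccccc3)c(OCc3ccccc3)c2)[C@H](O[C@@H]2C[C@H](C)CC[C@H]2C(C)C)O1 | intermediate
11 | chlorozinc enolate (3R,9R), as 10 with ZnCl on the enolate oxygen (not isolated) | Cl[Zn]OC1=C[C@@H](C2(SCCCS2)c2ccc(OCc3ccccc3)c(OCc3ccccc3)c2)[C@H](O[C@@H]2C[C@H](C)CC[C@H]2C(C)C)O1 | intermediate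
12 | all-trans Michael–aldol adduct (3R,4S,7R,9R): γ-lactone C5(=O)–O–C9–C3–C4 with OMen on C9, 2-ArC-1,3-dithian-2-yl (C2) on C3 and (R)-ArG(hydroxy)methyl (C7) on C4 | COc1cc(ccc1OCc1ccccc1)[C@H](O)[C@H]1C(=O)O[C@@H](O[C@@H]2C[C@H](C)CC[C@H]2C(C)C)[C@@H]1C1(SCCCS1)c1ccc(OCc2ccccc2)c(OCc2ccccc2)c1 | intermediate
13 | C7 TBS ether of 12 (3R,4S,7R,9R) | COc1cc(ccc1OCc1ccccc1)[C@H](O[Si](C)(C)C(C)(C)C)[C@H]1C(=O)O[C@@H](O[C@@H]2C[C@H](C)CC[C@H]2C(C)C)[C@@H]1C1(SCCCS1)c1ccc(OCc2ccccc2)c(OCc2ccccc2)c1 | intermediate
14 | C2 aryl ketone (3R,4S,7R,9R): as 13 with ArC–C(=O) on C3 | COc1cc(ccc1OCc1ccccc1)[C@H](O[Si](C)(C)C(C)(C)C)[C@H]1C(=O)O[C@@H](O[C@@H]2C[C@H](C)CC[C@H]2C(C)C)[C@@H]1C(=O)c1ccc(OCc2ccccc2)c(OCc2ccccc2)c1 | intermediate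
15 | (2S)-carbinol (2S,3S,4S,7R,9R): as 14 with (S)-ArC–CH(OH) on C3 | COc1cc(ccc1OCc1ccccc1)[C@H](O[Si](C)(C)C(C)(C)C)[C@H]1C(=O)O[C@@H](O[C@@H]2C[C@H](C)CC[C@H]2C(C)C)[C@@H]1[C@H](O)c1ccc(OCc2ccccc2)c(OCc2ccccc2)c1 | intermediate
16 | C9 aldehyde lactone (2S,3S,4S,7R): γ-lactone O1–C2–C3–C4–C5(=O), ArC on C2, CHO on C3 (trans to ArC), ArG–CH(OTBS) on C4 (cis to CHO) (not isolated) | COc1cc(ccc1OCc1ccccc1)[C@H](O[Si](C)(C)C(C)(C)C)[C@H]1C(=O)O[C@H](c2ccc(OCc3ccccc3)c(OCc3ccccc3)c2)[C@H]1C=O | intermediate
17 | C9 hydroxymethyl lactone (2S,3R,4S,7R): as 16 with CH2OH on C3 | COc1cc(ccc1OCc1ccccc1)[C@H](O[Si](C)(C)C(C)(C)C)[C@H]1C(=O)O[C@H](c2ccc(OCc3ccccc3)c(OCc3ccccc3)c2)[C@H]1CO | intermediate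
18 | C7,C9 bis-TBS lactone (2S,3R,4S,7R) | COc1cc(ccc1OCc1ccccc1)[C@H](O[Si](C)(C)C(C)(C)C)[C@H]1C(=O)O[C@H](c2ccc(OCc3ccccc3)c(OCc3ccccc3)c2)[C@H]1CO[Si](C)(C)C(C)(C)C | intermediate
19 | C2,C5 diol (2S,3R,4R,7R): open chain ArG–C7H(OTBS)–C4H(C5H2OH)–C3H(C9H2OTBS)–C2H(OH)–ArC | COc1cc(ccc1OCc1ccccc1)[C@H](O[Si](C)(C)C(C)(C)C)[C@@H](CO)[C@H](CO[Si](C)(C)C(C)(C)C)[C@H](O)c1ccc(OCc2ccccc2)c(OCc2ccccc2)c1 | intermediate
20 | C5 tosylate of 19 (2S,3R,4R,7R) (not isolated) | COc1cc(ccc1OCc1ccccc1)[C@H](O[Si](C)(C)C(C)(C)C)[C@@H](COS(=O)(=O)c1ccc(C)cc1)[C@H](CO[Si](C)(C)C(C)(C)C)[C@H](O)c1ccc(OCc2ccccc2)c(OCc2ccccc2)c1 | intermediate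
21 | protected oxolane (2S,3R,4R,7R): 2-ArC, 3-CH2OTBS (trans to ArC), 4-[(R)-ArG–CH(OTBS)] (cis to CH2OTBS) | COc1cc(ccc1OCc1ccccc1)[C@H](O[Si](C)(C)C(C)(C)C)[C@H]1CO[C@H](c2ccc(OCc3ccccc3)c(OCc3ccccc3)c2)[C@H]1CO[Si](C)(C)C(C)(C)C | intermediate
22 | tri-O-benzyl derivative of the target (2S,3R,4R,7R) | COc1cc(ccc1OCc1ccccc1)[C@H](O)[C@H]1CO[C@H](c2ccc(OCc3ccccc3)c(OCc3ccccc3)c2)[C@H]1CO | intermediate
23 | target (2S,3R,4R,7R) | COc1cc([C@H](O)[C@H]2CO[C@H](c3ccc(O)c(O)c3)[C@H]2CO)ccc1O | target

Total step count: 13. Longest linear sequence: 12 steps (1, 2, 4–13, from furfural); step 3 is a one-step side branch.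

Steps most likely to fail

Step 4. The process at risk is weak discrimination between the two faces of the aldehyde in the aldol event (C7), made worse by retro-aldol drift on warming or quenching. C3 and C4 are not in doubt. In the fallback, C7 is set by ketone reduction instead of by the aldol.
- It sets out from 12, taken as the whole carbinol fraction whatever its make-up at C7.
- Parikh–Doering oxidation (SO3·pyridine, DMSO, Et3N, CH2Cl2, 0 °C), which spares the dithiane, should give the C7 keto lactone F1. Its acidic C4 rests trans to C3.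
- Reduction with (S)-2-methyl-CBS-oxazaborolidine and BH3·SMe2, with ArG as the large group, should give the 7R carbinol. The route is rejoined at 12.

Step 8. The processes at risk are an acyl shift that lags behind direct hydride attack on the acylal, and epimerisation at C3 or β-elimination at the aldehyde stage. The fallback removes the auxiliary before C2 is unmasked, so that no aldehyde ever sits next to an acyloxy-bearing benzylic carbon.
- It sets out from 13. KOH and NaBH4 in aqueous EtOH followed by citric acid (saponification, in situ reduction, relactonisation) exchange the menthyl acetal for a C9 methylene and should give the C9-methylene dithianyl lactone F4.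
- MeI/CaCO3 as in step 6 unmasks the aroyl lactone F5.
- The reduction of step 7 gives the (2S)-carbinol lactone F6.
- NaN(SiMe3)2 (1 equiv, THF, −78 to −20 °C) moves the acyl group from O9 to the C2 oxygen. This is the translactonisation known for β-(α-hydroxybenzyl)butyrolactones, drawn by the less hindered primary alkoxide.
- TBSCl added to the same flask caps O9. The route is rejoined at 18.

Step 7. The processes at risk are poor facial selectivity or slow hydride transfer, because the α-branched C3 competes with the aryl ring as the large group and the bias of the substrate may oppose the catalyst. The fallback makes the configuration of the C2 carbinol irrelevant.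
- It sets out from 14. LiAlH4 (THF, 0 °C) reduces the ketone, the lactone and the liberated C9 hemiacetal in one operation to the C7-silylated triol F2 (either configuration at C2).
- Catalytic (1S)-camphor-10-sulfonic acid in CH2Cl2 over 4 Å sieves at 0 °C should ionise only the free, p-benzyloxy-stabilised C2 carbinol.
- O5 captures the cation, since O9 could only form an oxetane, and ArC settles trans to the C3 substituent. This closes the oxolane alcohol F3.
- Bu4NF then removes the C7 silyl group. The route is rejoined at 22.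

Further compounds
F1 | step 4 | C7 keto lactone (3R,4S,9R): as 12 with ArG–C(=O) on C4 | COc1cc(ccc1OCc1ccccc1)C(=O)[C@H]1C(=O)O[C@@H](O[C@@H]2C[C@H](C)CC[C@H]2C(C)C)[C@@H]1C1(SCCCS1)c1ccc(OCc2ccccc2)c(OCc2ccccc2)c1
F2 | step 7 | C7-silylated triol (3R,4R,7R, C2 undefined): ArG–CH(OTBS)–CH(CH2OH)–CH(CH2OH)–CH(OH)–ArC | COc1cc(ccc1OCc1ccccc1)[C@H](O[Si](C)(C)C(C)(C)C)[C@@H](CO)[C@H](CO)C(O)c1ccc(OCc2ccccc2)c(OCc2ccccc2)c1
F3 | step 7 | oxolane alcohol (2S,3R,4R,7R): as 21 with free C9 hydroxyl | COc1cc(ccc1OCc1ccccc1)[C@H](O[Si](C)(C)C(C)(C)C)[C@H]1CO[C@H](c2ccc(OCc3ccccc3)c(OCc3ccccc3)c2)[C@H]1CO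
F4 | step 8 | C9-methylene dithianyl lactone (3R,4S,7R): γ-lactone C5(=O)–O–C9H2–C3–C4, trans | COc1cc(ccc1OCc1ccccc1)[C@H](O[Si](C)(C)C(C)(C)C)[C@H]1C(=O)OC[C@@H]1C1(SCCCS1)c1ccc(OCc2ccccc2)c(OCc2ccccc2)c1
F5 | step 8 | aroyl lactone (3R,4S,7R): as F4 with ArC–C(=O) on C3 | COc1cc(ccc1OCc1ccccc1)[C@H](O[Si](C)(C)C(C)(C)C)[C@H]1C(=O)OC[C@@H]1C(=O)c1ccc(OCc2ccccc2)c(OCc2ccccc2)c1
F6 | step 8 | (2S)-carbinol lactone (2S,3R,4S,7R): as F5 with (S)-ArC–CH(OH) on C3 | COc1cc(ccc1OCc1ccccc1)[C@H](O[Si](C)(C)C(C)(C)C)[C@H]1C(=O)OC[C@@H]1[C@H](O)c1ccc(OCc2ccccc2)c(OCc2ccccc2)c1
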